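**Retrosynthetic overview**

1. The target is (1S,4S,5R,8S)-8-(3,4-dihydroxyphenyl)-4-(4-hydroxy-3-methoxyphenyl)-3,7-dioxabicyclo[3.3.0]octan-2-one; the last operations are debenzylation and deoxygenation of a C6 lactol.
2. The feature the plan rests on: the ring-fusion carbons C1 and C5, shared by the lactone ring (C1–C2(=O)–O3–C4–C5) and the ether ring (C5–C6–O7–C8–C1), are the α- and β-carbons of a butenolide whose γ-carbon is C6. C1 carries the catechol carbinol carbon C8 and C5 carries the guaiacyl carbinol carbon C4.
3. Key disconnections: C4–C5 (conjugate addition of a guaiacyl acyl-anion equivalent) and C1–C8 (aldol of the resulting enolate), both made in one pot on (5R)-5-menthyloxybutenolide.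
4. Ring order: the auxiliary-bearing lactone (C2–O–C6) comes first; one acid step then transposes it, closing the lactone ring at O3–C2 and the ether ring at O7–C6 together; C6 is finally reduced to CH2.
5. Building blocks: furfural, (−)-menthol, 4-(benzyloxy)-3-methoxybenzaldehyde and 3,4-bis(benzyloxy)benzaldehyde.

Key step: step 4

Remark on numbering: C1–C8 denote the atoms of the bicyclic core of the target throughout (3,7-dioxabicyclo[3.3.0]octan-2-one numbering).
Remark on C8: the aldol part of step 4 is not expected to fix the carbinol carbon C8 completely. The route is written for the (S)-carbinol, which passes with retention into the exo aryl group of the target; its epimer is returned to the route as described under the fallbacks.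
Remark on C6: the hemiacetal carbon of 15 is expected as an anomeric mixture; one anomer is drawn and the centre disappears in step 8.

**Route**

Step 1
Reactants: 1 furfural
Product: 3 5-hydroxyfuran-2(5H)-one, via furan endoperoxide 2 (not isolated)
Conditions: O2, hν (visible), rose bengal (tetrachlorotetraiodofluorescein disodium salt, cat.), MeOH, 20 °C
Reagents that add atoms: dioxygen, O=O
Why: Sensitised photooxygenation of a furan: singlet oxygen adds [4+2] across the ring to endoperoxide 2, whose formyl group is attacked by methanol and expelled as methyl formate while the peroxide bond breaks, leaving the γ-hydroxybutenolide as a racemic hemiacetal (no stereocentre is controlled here).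

Step 2
Reactants: 3 5-hydroxyfuran-2(5H)-one; 4 (−)-menthol
Product: 5 (5R)-5-[(1R,2S,5R)-menthyloxy]furan-2(5H)-one
Conditions: (1S)-(+)-10-camphorsulfonic acid (cat.), toluene, reflux, Dean–Stark; crystallisation from petroleum ether, mother liquor re-equilibrated with the same acid and recrystallised
Reagents that add atoms: none
Why: Acid-catalysed acetalisation of the cyclic hemiacetal gives both acetal epimers, which equilibrate under the acid, and because the (5R) epimer is the crystalline one, crystallisation with re-equilibration of the mother liquor (crystallisation-driven epimer enrichment) fixes the acetal carbon that later becomes C6.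

Step 3
Reactants: 6 4-(benzyloxy)-3-methoxybenzaldehyde
Product: 7 2-[4-(benzyloxy)-3-methoxyphenyl]-1,3-dithiane
Conditions: propane-1,3-dithiol (1.1 equiv), BF3·OEt2 (0.2 equiv), CH2Cl2, 0 °C → rt
Reagents that add atoms: propane-1,3-dithiol, SCCCS
Why: Lewis-acid-catalysed dithioacetalisation of an aromatic aldehyde (the handle for Corey–Seebach umpolung), which the aryl benzyl and methyl ethers survive at this catalyst loading and temperature.

Step 4
Reactants: 7 2-[4-(benzyloxy)-3-methoxyphenyl]-1,3-dithiane; 5 (5R)-5-[(1R,2S,5R)-menthyloxy]furan-2(5H)-one; 8 3,4-bis(benzyloxy)benzaldehyde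
Product: 12 (3S,4R,5R)-3-{(S)-[3,4-bis(benzyloxy)phenyl](hydroxy)methyl}-4-{2-[4-(benzyloxy)-3-methoxyphenyl]-1,3-dithian-2-yl}-5-[(1R,2S,5R)-menthyloxy]oxolan-2-one, via 2-lithio dithiane 9 (not isolated), via lithium lactone enolate 10 (not isolated), via lithium aldolate 11 (not isolated)
Conditions: n-BuLi (1.05 equiv), THF, −78 → −30 °C, 1 h; recool to −78 °C, 5 (1.0 equiv), 2 h; 8 (1.2 equiv), −78 °C, 1 h; AcOH in THF at −78 °C
Reagents that add atoms: none
Why: This is a tandem Michael addition–aldol (three-component coupling) of the kind known for lithiated 2-aryl-1,3-dithianes, 5-alkoxybutenolides and aldehydes: the soft sulfur-stabilised benzylic anion 9 adds to the β-carbon of 5 (bond C4–C5) and the lithium enolate 10 is trapped by aldehyde 8 (bond C1–C8) through a lithium-bridged six-membered transition state. No ring is closed in this step. C5 is set by the acetal carbon C6, because the nucleophile enters the butenolide face opposite to the menthyloxy group, and C1 is set by C5, because the aldehyde approaches the enolate face opposite to the large dithianyl group, which gives the all-trans lactone. The carbinol carbon C8 is set only by the aldol transition state, and for this ring-constrained (E)-enolate with a very large neighbouring substituent the control is expected to be weak, so 12 should be accompanied by its C8 epimer and is separated by chromatography. The step needs 1,4- over 1,2-addition (secured by the delocalised dithiane anion and the unhindered β-carbon), anti facial selectivity (secured by the single acetal stereocentre) and suppression of retro-aldol (secured by holding −78 °C and quenching cold with acid).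

Step 5
Reactants: 12 the dithianyl aldol adduct
Product: 13 (3S,4R,5R)-4-[4-(benzyloxy)-3-methoxybenzoyl]-3-{(S)-[3,4-bis(benzyloxy)phenyl](hydroxy)methyl}-5-[(1R,2S,5R)-menthyloxy]oxolan-2-one
Conditions: HgO (2 equiv), BF3·OEt2 (2 equiv), THF–H2O (85:15), rt
Reagents that add atoms: water, O
Why: Mercury-assisted hydrolysis of the S,S-acetal, in which the thiophilic mercury opens the dithiane to a thionium ion that water captures; the medium stays free of base, so C5 (now α to the ketone and β to the acyloxy group on C6) is neither epimerised nor lost by elimination, and no stereocentre is formed.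

Step 6
Reactants: 13 the aryl ketone
Product: 14 (3S,4S,5R)-4-{(S)-[4-(benzyloxy)-3-methoxyphenyl](hydroxy)methyl}-3-{(S)-[3,4-bis(benzyloxy)phenyl](hydroxy)methyl}-5-[(1R,2S,5R)-menthyloxy]oxolan-2-one
Conditions: LiAlH(OtBu)3 (2.5 equiv), THF, −78 → −30 °C; sat. aq. Rochelle salt; used crude
Reagents that add atoms: none
Why: Substrate-controlled hydride reduction of an α-branched aryl ketone (Felkin–Anh): with the C5–C1 bond (C1 carries the branched carbinol arm) as the large substituent anti to the incoming hydride and C5–H on the aryl side, hydride should enter the Re face and give the (S)-carbinol at C4, while the aluminium alkoxides formed at low temperature are too weakly nucleophilic to open the acyloxy acetal, so no aldehyde is set free in the presence of hydride and the lactone itself is not reduced.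

Step 7
Reactants: 14 the bis-carbinol menthyloxy lactone
Product: 15 (1S,4S,5S,6R,8S)-4-[4-(benzyloxy)-3-methoxyphenyl]-8-[3,4-bis(benzyloxy)phenyl]-6-hydroxy-3,7-dioxabicyclo[3.3.0]octan-2-one
Conditions: p-toluenesulfonic acid monohydrate (0.3 equiv), MeCN–H2O (10:1), 40 °C
Reagents that add atoms: water, O
Why: Acid-catalysed transposition of a masked aldehyde-acid (translactonisation plus hemiacetal formation): the acyloxy acetal ionises at C6, the C2 carboxyl lactonises onto the C4 hydroxyl (the only one that gives a five-membered lactone) and C6 is captured by the C8 hydroxyl (the only one that gives a five-membered hemiacetal) with loss of menthol, one water being consumed at C6 and one released at C2; C4 and C8 keep their configuration because only bonds from oxygen to C2 and C6 are exchanged, and the trans arrangement of the two arms on the old lactone becomes the cis ring fusion.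

Step 8
Reactants: 15 the lactol
Product: 16 (1S,4S,5R,8S)-4-[4-(benzyloxy)-3-methoxyphenyl]-8-[3,4-bis(benzyloxy)phenyl]-3,7-dioxabicyclo[3.3.0]octan-2-one
Conditions: Et3SiH (4 equiv), BF3·OEt2 (2 equiv), CH2Cl2, −78 → −20 °C; sat. aq. NaHCO3
Reagents that add atoms: none
Why: Ionic hydrogenation of a lactol, in which BF3 ionises the hemiacetal to the cyclic oxocarbenium ion at C6 and the silane reduces it to CH2; at low temperature this ion should form far faster than the benzylic C4–O3 and C8–O7 bonds ionise, so the lactone, the benzylic ether and all four stereocentres are kept.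

Step 9
Reactants: 16 the tribenzyl ether
Product: 17 (1S,4S,5R,8S)-8-(3,4-dihydroxyphenyl)-4-(4-hydroxy-3-methoxyphenyl)-3,7-dioxabicyclo[3.3.0]octan-2-one
Conditions: H2 (1 atm), 10% Pd/C, EtOAc, rt, stopped as soon as debenzylation is complete
Reagents that add atoms: none
Why: Catalytic hydrogenolysis of aryl benzyl ethers, which in a neutral aprotic solvent should be much faster than cleavage of the alkyl benzylic C–O bonds at C4 and C8, and which touches no stereocentre.

**Compound list**

1 | furfural | O=Cc1ccco1 | starting material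
2 | 1-formyl-2,3,7-trioxabicyclo[2.2.1]hept-5-ene (furan endoperoxide, racemic) | O=CC12C=CC(OO1)O2 | intermediate
3 | 5-hydroxyfuran-2(5H)-one (racemic) | OC1OC(=O)C=C1 | intermediate
4 | (−)-menthol, (1R,2S,5R) | C[C@@H]1CC[C@H]([C@@H](C1)O)C(C)C | starting material
5 | (5R)-5-[(1R,2S,5R)-menthyloxy]furan-2(5H)-one | C[C@@H]1CC[C@H]([C@@H](C1)O[C@@H]1OC(=O)C=C1)C(C)C | intermediate
6 | 4-(benzyloxy)-3-methoxybenzaldehyde | COc1cc(C=O)ccc1OCc1ccccc1 | starting material
7 | 2-[4-(benzyloxy)-3-methoxyphenyl]-1,3-dithiane | COc1cc(C2SCCCS2)ccc1OCc1ccccc1 | intermediate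
8 | 3,4-bis(benzyloxy)benzaldehyde | O=Cc1ccc(OCc2ccccc2)c(OCc2ccccc2)c1 | starting material
9 | 2-lithio-2-[4-(benzyloxy)-3-methoxyphenyl]-1,3-dithiane | COc1cc(C2([Li])SCCCS2)ccc1OCc1ccccc1 | intermediate
10 | lithium enolate of (4R,5R)-4-{2-[4-(benzyloxy)-3-methoxyphenyl]-1,3-dithian-2-yl}-5-(menthyloxy)oxolan-2-one | C[C@@H]1CC[C@H]([C@@H](C1)O[C@@H]1OC(O[Li])=C[C@H]1C1(c2ccc(OCc3ccccc3)c(OC)c2)SCCCS1)C(C)C | intermediate
11 | lithium alkoxide (aldolate) of 12 | C[C@@H]1CC[C@H]([C@@H](C1)O[C@@H]1OC(=O)[C@H]([C@H](O[Li])c2ccc(OCc3ccccc3)c(OCc3ccccc3)c2)[C@H]1C1(c2ccc(OCc3ccccc3)c(OC)c2)SCCCS1)C(C)C | intermediate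
12 | (3S,4R,5R)-3-{(S)-[3,4-bis(benzyloxy)phenyl](hydroxy)methyl}-4-{2-[4-(benzyloxy)-3-methoxyphenyl]-1,3-dithian-2-yl}-5-[(1R,2S,5R)-menthyloxy]oxolan-2-one | C[C@@H]1CC[C@H]([C@@H](C1)O[C@@H]1OC(=O)[C@H]([C@H](O)c2ccc(OCc3ccccc3)c(OCc3ccccc3)c2)[C@H]1C1(c2ccc(OCc3ccccc3)c(OC)c2)SCCCS1)C(C)C | intermediate
13 | (3S,4R,5R)-4-[4-(benzyloxy)-3-methoxybenzoyl]-3-{(S)-[3,4-bis(benzyloxy)phenyl](hydroxy)methyl}-5-[(1R,2S,5R)-menthyloxy]oxolan-2-one | C[C@@H]1CC[C@H]([C@@H](C1)O[C@@H]1OC(=O)[C@H]([C@H](O)c2ccc(OCc3ccccc3)c(OCc3ccccc3)c2)[C@H]1C(=O)c1ccc(OCc2ccccc2)c(OC)c1)C(C)C | intermediate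
14 | (3S,4S,5R)-4-{(S)-[4-(benzyloxy)-3-methoxyphenyl](hydroxy)methyl}-3-{(S)-[3,4-bis(benzyloxy)phenyl](hydroxy)methyl}-5-[(1R,2S,5R)-menthyloxy]oxolan-2-one | C[C@@H]1CC[C@H]([C@@H](C1)O[C@@H]1OC(=O)[C@H]([C@H](O)c2ccc(OCc3ccccc3)c(OCc3ccccc3)c2)[C@H]1[C@H](O)c1ccc(OCc2ccccc2)c(OC)c1)C(C)C | intermediate
15 | (1S,4S,5S,6R,8S)-4-[4-(benzyloxy)-3-methoxyphenyl]-8-[3,4-bis(benzyloxy)phenyl]-6-hydroxy-3,7-dioxabicyclo[3.3.0]octan-2-one (one anomer drawn) | COc1cc([C@H]2OC(=O)[C@H]3[C@@H]2[C@H](O)O[C@@H]3c2ccc(OCc3ccccc3)c(OCc3ccccc3)c2)ccc1OCc1ccccc1 | intermediate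
16 | (1S,4S,5R,8S)-4-[4-(benzyloxy)-3-methoxyphenyl]-8-[3,4-bis(benzyloxy)phenyl]-3,7-dioxabicyclo[3.3.0]octan-2-one | COc1cc([C@H]2OC(=O)[C@H]3[C@@H]2CO[C@@H]3c2ccc(OCc3ccccc3)c(OCc3ccccc3)c2)ccc1OCc1ccccc1 | intermediate
17 | (1S,4S,5R,8S)-8-(3,4-dihydroxyphenyl)-4-(4-hydroxy-3-methoxyphenyl)-3,7-dioxabicyclo[3.3.0]octan-2-one | COc1cc([C@H]2OC(=O)[C@H]3[C@@H]2CO[C@@H]3c2ccc(O)c(O)c2)ccc1O | target

**Step count and risks**

Total step count: 9. Longest linear sequence: 8 steps (1 → 2 → 4 → 5 → 6 → 7 → 8 → 9, from furfural).

Steps most likely to fail: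

1. Step 4. What may go wrong is incomplete stereocontrol at the carbinol carbon in the aldol addition, together with loss of adduct by retro-aldol if the aldolate warms before the quench. The fallback sets out from 12 taken as the unseparated mixture with its C8 epimer, (3S,4R,5R)-3-{(R)-[3,4-bis(benzyloxy)phenyl](hydroxy)methyl}-4-{2-[4-(benzyloxy)-3-methoxyphenyl]-1,3-dithian-2-yl}-5-[(1R,2S,5R)-menthyloxy]oxolan-2-one F1. Parikh–Doering oxidation (SO3·pyridine, DMSO, i-Pr2NEt, CH2Cl2, 0 °C, conditions that leave the dithiane sulfur alone) should converge both epimers on the β-keto lactone (3S,4R,5R)-3-[3,4-bis(benzyloxy)benzoyl]-4-{2-[4-(benzyloxy)-3-methoxyphenyl]-1,3-dithian-2-yl}-5-[(1R,2S,5R)-menthyloxy]oxolan-2-one F2. Reduction of F2 with Zn(BH4)2 (Et2O, −20 °C) is then chelation-controlled: zinc held between the ketone and the lactone carbonyl keeps the two C=O groups syn, and hydride should enter from the open face turned away from the lactone ring, giving the syn (S) carbinol. The fallback comes back to the route at 12.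

2. Step 6. What may go wrong is poor facial selectivity of hydride delivery to the ketone, or migration of the lactone onto the new alkoxide followed by reduction of the aldehyde that is then set free. The fallback replaces substrate control by reagent control. It sets out from 13 and uses a CBS reduction: (R)-tetrahydro-1-methyl-3,3-diphenyl-1H,3H-pyrrolo[1,2-c][1,3,2]oxazaborole (1 equiv), BH3·SMe2 (2.5 equiv), THF, −20 °C, then MeOH. With the aryl group as the large substituent this catalyst should deliver hydride to the Re face, and the boron alkoxides formed cannot attack the lactone. It comes back to the route at 14 and makes no new compound (F0).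

3. Step 9. What may go wrong is hydrogenolysis running on into the benzylic C4–O3 and C8–O7 bonds once the aryl benzyl ethers are gone, opening the lactone or the ether ring. The fallback removes the benzyl groups without hydrogen. It sets out from 16 and uses BCl3 (6 equiv) with pentamethylbenzene (9 equiv) as a non-basic benzyl-cation scavenger in CH2Cl2 at −78 °C, quenched cold with MeOH; the aryl methyl ether should survive at this temperature. It comes back to the route at 17 and makes no new compound (F0).

**Further compounds**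

F1 | step 4 | (3S,4R,5R)-3-{(R)-[3,4-bis(benzyloxy)phenyl](hydroxy)methyl}-4-{2-[4-(benzyloxy)-3-methoxyphenyl]-1,3-dithian-2-yl}-5-[(1R,2S,5R)-menthyloxy]oxolan-2-one | C[C@@H]1CC[C@H]([C@@H](C1)O[C@@H]1OC(=O)[C@H]([C@@H](O)c2ccc(OCc3ccccc3)c(OCc3ccccc3)c2)[C@H]1C1(c2ccc(OCc3ccccc3)c(OC)c2)SCCCS1)C(C)C
F2 | step 4 | (3S,4R,5R)-3-[3,4-bis(benzyloxy)benzoyl]-4-{2-[4-(benzyloxy)-3-methoxyphenyl]-1,3-dithian-2-yl}-5-[(1R,2S,5R)-menthyloxy]oxolan-2-one | C[C@@H]1CC[C@H]([C@@H](C1)O[C@@H]1OC(=O)[C@H](C(=O)c2ccc(OCc3ccccc3)c(OCc3ccccc3)c2)[C@H]1C1(c2ccc(OCc3ccccc3)c(OC)c2)SCCCS1)C(C)C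
F0 | step 6 | none | none
F0 | step 9 | none | none
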